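**Plan**
1. Retrosynthesis: cut the C4–C4a bond of the flavanone (pyranone ring closed onto ring A), then the O1–aryl ether of ring A, then C2–C3, then the C8''–C bond of the flavone; the flavone itself is luteolin.
2. Forward: luteolin → protected 8-allyl-7-hydroxyflavone (Claisen) → (E)-cinnamyl-type boronate → homoallylic alcohol with 4-(benzyloxy)benzaldehyde → O-arylation with ring A → vinyl group cleaved to C4, which closes on O7'' as a five-membered lactone.
3. Key event: O7'' and C8'' are ortho neighbours on the flavone, so C4 can be held on O7'' as a benzofuran-2(3H)-one. Ring A is a twofold-symmetric 1,3,5-trioxygenated arene with an ortho carbon six atoms from C4. The lactone passes C4 from O7'' to C4a: a skeletal rearrangement (3-substituted benzofuranone → 3-arylchroman-4-one) that closes the pyranone ring, consumes the temporary lactone and leaves 7''-OH as the only free hydroxyl.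
4. Stereochemistry: C2 (R) comes from a chiral phosphoric acid-catalysed allylboration and is kept through the C–O coupling; C3 (S) is set by equilibration to the trans-2,3-diaryl arrangement in the key step, so both C3 epimers converge.
5. End game: sulfation of the lone 7''-OH, then one hydrogenolysis removes four benzyl ethers and the diphenylmethylene ketal.

Key step: step 12

Remark: 1-bromo-3,5-bis(benzyloxy)benzene (18) is taken as a purchasable building block.
Remark: the aryl sulfates 28 and 29 are handled as salts and are written as the free acids.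
Remark: from 17 to 25 the minor C3 epimer is carried along; names and SMILES show the major (anti-derived) isomer.
Notation: Fl = 5-(benzyloxy)-2-(2,2-diphenyl-1,3-benzodioxol-5-yl)-4-oxo-4H-chromen-8-yl (the group on O7'' is given each time); ArA = 3,5-bis(benzyloxy)phenyl; Ar' = 4-(benzyloxy)phenyl. C2, C3, C4 are the flavanone atoms; doubly primed numbers are the flavone atoms.

**Step 1**
Reactants: 1 luteolin; 2 dichlorodiphenylmethane
Product: 3 2-(2,2-diphenyl-1,3-benzodioxol-5-yl)-5,7-dihydroxy-4H-chromen-4-one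
Conditions: Ph2CCl2 (1.5 equiv), Ph2O, 175 °C
Reagents that add atoms: dichlorodiphenylmethane, ClC(Cl)(c1ccccc1)c1ccccc1
Why: Ketalisation of a catechol with a gem-dichloride, which should take only the 3',4'-diol because only it can close the five-membered 1,3-benzodioxole.

**Step 2**
Reactants: 3; 4 allyl bromide; 5 benzyl bromide
Product: 7 7-(allyloxy)-5-(benzyloxy)-2-(2,2-diphenyl-1,3-benzodioxol-5-yl)-4H-chromen-4-one, via 7-O-allyl ether 6 (not isolated)
Conditions: allyl bromide (1.05 equiv), K2CO3, DMF, rt; then BnBr (2 equiv), K2CO3, 70 °C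
Reagents that add atoms: allyl bromide, C=CCBr; benzyl bromide, BrCc1ccccc1
Why: Two Williamson etherifications in order of acidity: the 7-OH, para to the pyranone carbonyl, should react at room temperature and the hydrogen-bonded 5-OH only with benzyl bromide on heating.

**Step 3**
Reactants: 7
Product: 8 8-allyl-5-(benzyloxy)-2-(2,2-diphenyl-1,3-benzodioxol-5-yl)-7-hydroxy-4H-chromen-4-one
Conditions: PhNEt2, 200 °C, sealed tube
Reagents that add atoms: none
Why: Aromatic Claisen rearrangement ([3,3]-sigmatropic shift, then tautomerisation), which in 5-O-alkyl-7-allyloxyflavones should deliver the allyl group to C8'' (the ortho carbon joined to C7'' by the bond of higher double-bond character) and set O7''–H free.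

**Step 4**
Reactants: 8; 9 triisopropylsilyl triflate
Product: 10 8-allyl-5-(benzyloxy)-2-(2,2-diphenyl-1,3-benzodioxol-5-yl)-7-(triisopropylsilyloxy)-4H-chromen-4-one
Conditions: TIPSOTf, 2,6-lutidine, CH2Cl2, 0 °C to rt
Reagents that add atoms: triisopropylsilyl triflate, CC(C)[Si](OS(=O)(=O)C(F)(F)F)(C(C)C)C(C)C
Why: Silylation of the phenol to a base-stable, fluoride-labile ether that is orthogonal to the benzyl groups and masks O7'' until the lactone is made.

**Step 5**
Reactants: 10; 11 acetic acid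
Product: 12 (E)-3-[Fl, 7-OTIPS]prop-2-en-1-yl acetate
Conditions: Pd(OAc)2 (10 mol%), 1,4-benzoquinone (2 equiv), DMSO–AcOH 1:1, 40 °C
Reagents that add atoms: acetic acid, CC(=O)O
Why: Sulfoxide-promoted palladium-catalysed allylic C–H acetoxylation, in which divalent palladium should cleave the benzylic–allylic C–H bond to a π-allyl complex that acetate opens at the terminal carbon, giving the conjugated (E)-linear acetate.

**Step 6**
Reactants: 12; 13 bis(pinacolato)diboron
Product: 14 (E)-3-[Fl, 7-OTIPS]prop-2-en-1-ylboronic acid pinacol ester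
Conditions: Pd(dba)2 (5 mol%), B2pin2, DMSO, 50 °C
Reagents that add atoms: bis(pinacolato)diboron, CC1(C)OB(OC1(C)C)B1OC(C)(C)C(C)(C)O1
Why: Miyaura borylation of an allylic acetate (oxidative addition to zerovalent palladium, transmetalation with the diboron, reductive elimination at the unhindered terminus), which should give the (E)-γ-aryl allylboronate.

**Step 7**
Reactants: 14; 15 4-(benzyloxy)benzaldehyde
Product: 17 (1R,2S)-1-Ar'-2-[Fl, 7-OTIPS]but-3-en-1-ol, via pinacol borate ester 16 (not isolated)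
Conditions: (R)-TRIP (10 mol%), 4 Å MS, toluene, −30 °C to rt; aqueous work-up
Reagents that add atoms: 4-(benzyloxy)benzaldehyde, O=Cc1ccc(OCc2ccccc2)cc1
Why: Chiral phosphoric acid-catalysed allylboration through a closed chair transition state, in which the (E)-boronate should give the anti adduct and the acid, hydrogen-bonded to a boronate oxygen, should select the aldehyde face that makes the carbinol carbon (flavanone C2) R (the (R)-acid is chosen by analogy with benzaldehyde, the (S)-acid is used if the sense is reversed), while the configuration at the aryl-bearing carbon (flavanone C3) does not matter because it is equilibrated in step 12.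

**Step 8**
Reactants: 17; 18 1-bromo-3,5-bis(benzyloxy)benzene
Product: 19 (1R,2S)-1-(ArA-oxy)-1-Ar'-2-[Fl, 7-OTIPS]but-3-ene
Conditions: [Pd(C3H5)Cl]2 (5 mol%), RockPhos (12 mol%), Cs2CO3, toluene, 90 °C
Reagents that add atoms: 1-bromo-3,5-bis(benzyloxy)benzene, Brc1cc(OCc2ccccc2)cc(OCc2ccccc2)c1
Why: Palladium-catalysed C–O cross-coupling of a secondary alcohol with an aryl bromide (Buchwald–Hartwig etherification), which forms the bond at the aryl carbon and should therefore keep C2 as R, the bulky biarylphosphine favouring C–O reductive elimination over β-hydride elimination.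

**Step 9**
Reactants: 19
Product: 20 (1R,2S)-1-(ArA-oxy)-1-Ar'-2-[Fl, 7-OH]but-3-ene
Conditions: TBAF, AcOH, THF, 0 °C
Reagents that add atoms: none
Why: Fluoride cleavage of the aryl silyl ether, harmless here because no carbonyl group yet stands β to the aryloxy group.

**Step 10**
Reactants: 20; 21 sodium periodate
Product: 24 lactol (2-hydroxy-2,3-dihydrofuran ring closed between C4 and O7'' and fused at C7''/C8'', C3 S, carrying the (R)-(ArA-oxy)(Ar')methyl group, anomers), via vicinal diol 22 (not isolated), via hydroxy aldehyde 23 (not isolated)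
Conditions: OsO4 (2 mol%), NaIO4 (3 equiv), THF–H2O 3:1, 0 °C to rt
Reagents that add atoms: sodium periodate, [Na+].[O-]I(=O)(=O)=O (its oxygen is passed on by catalytic osmium tetroxide, O=[Os](=O)(=O)=O)
Why: Lemieux–Johnson oxidation, in which OsO4 should dihydroxylate only the isolated monosubstituted alkene (the flavone C2''=C3'' bond is an electron-poor enone), periodate cleaves the diol, and the aldehyde is trapped at once by the neighbouring 7''-OH as a five-membered lactol that shields the β-aryloxy aldehyde from elimination.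

**Step 11**
Reactants: 24
Product: 25 lactone (benzofuran-2(3H)-one ring on O7''/C8'', C3 S, carrying the (R)-(ArA-oxy)(Ar')methyl group)
Conditions: Dess–Martin periodinane, CH2Cl2, rt; used without chromatography
Reagents that add atoms: none
Why: Dess–Martin oxidation of a lactol to the lactone under neutral conditions, chosen because the β-aryloxy lactone, with its acidic C3–H, would eliminate the aryloxide with base.

**Step 12**
Reactants: 25
Product: 26 (2R,3S)-5,7-bis(benzyloxy)-2-Ar'-3-[Fl, 7-OH]chroman-4-one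
Conditions: Sc(OTf)3 (20 mol%), CH2Cl2–MeNO2 4:1, 0.01 M, 0 °C to rt
Reagents that add atoms: none
Why: Proposed new method: Sc(OTf)3 binds the flavone carbonyl and the lactone carbonyl, which makes O7'' the leaving group of a vinylogous acyloxypyrylium ester; an ortho carbon of the ArA-oxy ring, held six atoms from C4, attacks this carbonyl, the cis-fused benzofuro-chromane (pterocarpan-like) hemiketal so formed rearomatises and collapses with loss of the flavone 7-oxide, so that C4 moves from O7'' to C4a. The closest known reaction types are the Lewis acid Fries rearrangement and Friedel–Crafts acylation with aryl esters, and the cyclisation of 3-aryloxypropanoic acids to chroman-4-ones. The pyranone ring closes in the 6-exo-trig mode at the lactone carbonyl while the five-membered lactone opens. C2 is not touched and stays R; C3 is under thermodynamic control, because the lactone and then the 3-aryl ketone enolise under the Lewis acid and both C3 epimers settle in the trans-diequatorial 2,3-diaryl arrangement (3S), which is also the one the anti adduct of step 7 delivers directly. The step needs C-acylation to outrun ionisation or β-elimination at the benzylic C2–O1 bond and needs a single site of attack: the β-carbonyl group retards ionisation as it does in flavanones themselves, a six-membered ring can form only through an ortho carbon, the two ortho carbons are equivalent by the symmetry of ring A, and the para carbon cannot reach. The only hydroxyl set free is 7''-OH, the sulfation site.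

**Step 13**
Reactants: 26; 27 sulfur trioxide–pyridine complex
Product: 28 7''-O-sulfate (hydrogen sulfate) of 26
Conditions: SO3·pyridine (5 equiv), pyridine, rt
Reagents that add atoms: sulfur trioxide–pyridine complex, [O-]S(=O)(=O)[n+]1ccccc1
Why: O-Sulfation of a phenol with the SO3–pyridine complex, regioselective because 7''-OH is the only free hydroxyl, under a base too weak to open the flavanone ring.

**Step 14**
Reactants: 28
Product: 29 (2R,3S)-3-[2-(3,4-dihydroxyphenyl)-5-hydroxy-4-oxo-7-(sulfooxy)-4H-chromen-8-yl]-5,7-dihydroxy-2-(4-hydroxyphenyl)chroman-4-one (target)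
Conditions: H2 (1 atm), Pd/C (10 wt%), THF–MeOH, rt
Reagents that add atoms: none
Why: Catalytic hydrogenolysis of the four benzyl aryl ethers and of the diphenylmethylene ketal, under which the aryl sulfate monoester, the flavone enone and the flavanone should survive.

**Compound list**
1 | luteolin | O=c1cc(-c2ccc(O)c(O)c2)oc2cc(O)cc(O)c12 | starting material
2 | dichlorodiphenylmethane | ClC(Cl)(c1ccccc1)c1ccccc1 | starting material
3 | 2-(2,2-diphenyl-1,3-benzodioxol-5-yl)-5,7-dihydroxy-4H-chromen-4-one | O=c1cc(-c2ccc3OC(c4ccccc4)(c4ccccc4)Oc3c2)oc2cc(O)cc(O)c12 | intermediate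
4 | allyl bromide | C=CCBr | starting material
5 | benzyl bromide | BrCc1ccccc1 | starting material
6 | 7-(allyloxy)-2-(2,2-diphenyl-1,3-benzodioxol-5-yl)-5-hydroxy-4H-chromen-4-one | O=c1cc(-c2ccc3OC(c4ccccc4)(c4ccccc4)Oc3c2)oc2cc(OCC=C)cc(O)c12 | intermediate (not isolated)
7 | 7-(allyloxy)-5-(benzyloxy)-2-(2,2-diphenyl-1,3-benzodioxol-5-yl)-4H-chromen-4-one | O=c1cc(-c2ccc3OC(c4ccccc4)(c4ccccc4)Oc3c2)oc2cc(OCC=C)cc(OCc3ccccc3)c12 | intermediate
8 | 8-allyl-5-(benzyloxy)-2-(2,2-diphenyl-1,3-benzodioxol-5-yl)-7-hydroxy-4H-chromen-4-one | O=c1cc(-c2ccc3OC(c4ccccc4)(c4ccccc4)Oc3c2)oc2c(CC=C)c(O)cc(OCc3ccccc3)c12 | intermediate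
9 | triisopropylsilyl triflate | CC(C)[Si](OS(=O)(=O)C(F)(F)F)(C(C)C)C(C)C | starting material
10 | 8-allyl-5-(benzyloxy)-2-(2,2-diphenyl-1,3-benzodioxol-5-yl)-7-(triisopropylsilyloxy)-4H-chromen-4-one | O=c1cc(-c2ccc3OC(c4ccccc4)(c4ccccc4)Oc3c2)oc2c(CC=C)c(O[Si](C(C)C)(C(C)C)C(C)C)cc(OCc3ccccc3)c12 | intermediate
11 | acetic acid | CC(=O)O | starting material
12 | (E)-3-[Fl, 7-OTIPS]prop-2-en-1-yl acetate | O=c1cc(-c2ccc3OC(c4ccccc4)(c4ccccc4)Oc3c2)oc2c(/C=C/COC(C)=O)c(O[Si](C(C)C)(C(C)C)C(C)C)cc(OCc3ccccc3)c12 | intermediate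
13 | bis(pinacolato)diboron | CC1(C)OB(OC1(C)C)B1OC(C)(C)C(C)(C)O1 | starting material
14 | (E)-3-[Fl, 7-OTIPS]prop-2-en-1-ylboronic acid pinacol ester | O=c1cc(-c2ccc3OC(c4ccccc4)(c4ccccc4)Oc3c2)oc2c(/C=C/CB3OC(C)(C)C(C)(C)O3)c(O[Si](C(C)C)(C(C)C)C(C)C)cc(OCc3ccccc3)c12 | intermediate
15 | 4-(benzyloxy)benzaldehyde | O=Cc1ccc(OCc2ccccc2)cc1 | starting material
16 | pinacol borate ester of 17 | CC1(C)OB(O[C@@H](c2ccc(OCc3ccccc3)cc2)[C@@H](C=C)c2c(O[Si](C(C)C)(C(C)C)C(C)C)cc(OCc3ccccc3)c3c(=O)cc(-c4ccc5OC(c6ccccc6)(c6ccccc6)Oc5c4)oc23)OC1(C)C | intermediate (not isolated)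
17 | (1R,2S)-1-[4-(benzyloxy)phenyl]-2-[Fl, 7-OTIPS]but-3-en-1-ol | O[C@@H](c1ccc(OCc2ccccc2)cc1)[C@@H](C=C)c1c(O[Si](C(C)C)(C(C)C)C(C)C)cc(OCc2ccccc2)c2c(=O)cc(-c3ccc4OC(c5ccccc5)(c5ccccc5)Oc4c3)oc12 | intermediate
18 | 1-bromo-3,5-bis(benzyloxy)benzene | Brc1cc(OCc2ccccc2)cc(OCc2ccccc2)c1 | starting material
19 | (1R,2S)-1-[3,5-bis(benzyloxy)phenoxy]-1-[4-(benzyloxy)phenyl]-2-[Fl, 7-OTIPS]but-3-ene | c1ccccc1COc1cc(OCc2ccccc2)cc(O[C@@H](c2ccc(OCc3ccccc3)cc2)[C@@H](C=C)c2c(O[Si](C(C)C)(C(C)C)C(C)C)cc(OCc3ccccc3)c3c(=O)cc(-c4ccc5OC(c6ccccc6)(c6ccccc6)Oc5c4)oc23)c1 | intermediate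
20 | (1R,2S)-1-[3,5-bis(benzyloxy)phenoxy]-1-[4-(benzyloxy)phenyl]-2-[Fl, 7-OH]but-3-ene | c1ccccc1COc1cc(OCc2ccccc2)cc(O[C@@H](c2ccc(OCc3ccccc3)cc2)[C@@H](C=C)c2c(O)cc(OCc3ccccc3)c3c(=O)cc(-c4ccc5OC(c6ccccc6)(c6ccccc6)Oc5c4)oc23)c1 | intermediate
21 | sodium periodate | [Na+].[O-]I(=O)(=O)=O | starting material
22 | vicinal diol from 20 (vinyl group dihydroxylated; new carbinol centre unassigned) | c1ccccc1COc1cc(OCc2ccccc2)cc(O[C@@H](c2ccc(OCc3ccccc3)cc2)[C@@H](C(O)CO)c2c(O)cc(OCc3ccccc3)c3c(=O)cc(-c4ccc5OC(c6ccccc6)(c6ccccc6)Oc5c4)oc23)c1 | intermediate (not isolated)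
23 | (2S,3R)-3-[3,5-bis(benzyloxy)phenoxy]-3-[4-(benzyloxy)phenyl]-2-[Fl, 7-OH]propanal | c1ccccc1COc1cc(OCc2ccccc2)cc(O[C@@H](c2ccc(OCc3ccccc3)cc2)[C@@H](C=O)c2c(O)cc(OCc3ccccc3)c3c(=O)cc(-c4ccc5OC(c6ccccc6)(c6ccccc6)Oc5c4)oc23)c1 | intermediate (not isolated)
24 | lactol of 23 on O7'' (C3 S, exocyclic carbon R, anomers) | c1ccccc1COc1cc(OCc2ccccc2)cc(O[C@@H](c2ccc(OCc3ccccc3)cc2)[C@H]2C(O)Oc3cc(OCc4ccccc4)c4c(=O)cc(-c5ccc6OC(c7ccccc7)(c7ccccc7)Oc6c5)oc4c32)c1 | intermediate
25 | lactone on O7''/C8'' (benzofuran-2(3H)-one, C3 S, exocyclic carbon R) | c1ccccc1COc1cc(OCc2ccccc2)cc(O[C@@H](c2ccc(OCc3ccccc3)cc2)[C@H]2C(=O)Oc3cc(OCc4ccccc4)c4c(=O)cc(-c5ccc6OC(c7ccccc7)(c7ccccc7)Oc6c5)oc4c32)c1 | intermediate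
26 | (2R,3S)-5,7-bis(benzyloxy)-2-[4-(benzyloxy)phenyl]-3-[5-(benzyloxy)-2-(2,2-diphenyl-1,3-benzodioxol-5-yl)-7-hydroxy-4-oxo-4H-chromen-8-yl]chroman-4-one | O=C1c2c(OCc3ccccc3)cc(OCc3ccccc3)cc2O[C@@H](c2ccc(OCc3ccccc3)cc2)[C@@H]1c1c(O)cc(OCc2ccccc2)c2c(=O)cc(-c3ccc4OC(c5ccccc5)(c5ccccc5)Oc4c3)oc12 | intermediate
27 | sulfur trioxide–pyridine complex | [O-]S(=O)(=O)[n+]1ccccc1 | starting material
28 | 7''-O-sulfate (hydrogen sulfate) of 26 | O=C1c2c(OCc3ccccc3)cc(OCc3ccccc3)cc2O[C@@H](c2ccc(OCc3ccccc3)cc2)[C@@H]1c1c(OS(=O)(=O)O)cc(OCc2ccccc2)c2c(=O)cc(-c3ccc4OC(c5ccccc5)(c5ccccc5)Oc4c3)oc12 | intermediate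
29 | (2R,3S)-3-[2-(3,4-dihydroxyphenyl)-5-hydroxy-4-oxo-7-(sulfooxy)-4H-chromen-8-yl]-5,7-dihydroxy-2-(4-hydroxyphenyl)chroman-4-one | O=C1c2c(O)cc(O)cc2O[C@@H](c2ccc(O)cc2)[C@@H]1c1c(OS(=O)(=O)O)cc(O)c2c(=O)cc(-c3ccc(O)c(O)c3)oc12 | target

Total step count: 14. Longest linear sequence: 14 steps (from luteolin).

**Steps most likely to fail**

1. Step 12 (proposed new method). The acyl transfer may lose out to acid-catalysed β-elimination of 3,5-bis(benzyloxy)phenol from the enolised lactone, or to ionisation at C2, before ring A attacks C4. The fallback uses the classical acid cyclisation and sets out from 19. Lemieux–Johnson cleavage of the vinyl group with the silyl ether still in place (OsO4 cat., NaIO4, THF–H2O) gives (2S,3R)-3-(ArA-oxy)-3-Ar'-2-[Fl, 7-OTIPS]propanal F1. Pinnick oxidation (NaClO2, NaH2PO4, 2-methyl-2-butene, t-BuOH–H2O) gives (2S,3R)-3-(ArA-oxy)-3-Ar'-2-[Fl, 7-OTIPS]propanoic acid F2. Trifluoroacetic anhydride in CH2Cl2 at 0 °C closes the ring by intramolecular Friedel–Crafts acylation through the mixed anhydride, with the same C3 equilibration, to (2R,3S)-5,7-bis(benzyloxy)-2-Ar'-3-[Fl, 7-OTIPS]chroman-4-one F3. HF·pyridine in THF removes the silyl group and the route is rejoined at 26.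

2. Step 8. The alkoxide on palladium may undergo β-hydride elimination (oxidation of the benzylic alcohol, reduction of 18), the vinyl group may be arylated in a Heck reaction, or the silyl group may be lost. The fallback delivers the aryl group without a transition metal and sets out from 17. [3,5-Bis(benzyloxy)phenyl](mesityl)iodonium tetrafluoroborate F4 is made from 3,5-bis(benzyloxy)phenylboronic acid and iodomesitylene diacetate with BF3·OEt2 in CH2Cl2. It arylates the sodium alkoxide of 17 (NaH, toluene, rt) by ligand coupling at hypervalent iodine, again with retention at C2, and the route is rejoined at 19.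

3. Step 7. The γ-carbon of 14 is flanked by the silyloxy group on C7'' and the pyranone oxygen, so the allylboration may be slow, and the face selectivity at the aldehyde may be poor. The fallback makes the C2–C3 bond by an asymmetric Nozaki–Hiyama–Kishi reaction and sets out from 12. Methanolysis (K2CO3 cat., MeOH, 0 °C) gives (E)-3-[Fl, 7-OTIPS]prop-2-en-1-ol F5. Corey–Kim chlorination (NCS, Me2S, CH2Cl2, −20 °C) gives (E)-3-[Fl, 7-OTIPS]prop-2-en-1-yl chloride F6. CrCl2 with a chiral oxazoline–sulfonamide ligand and Et3N in THF converts F6 into the allylchromium reagent, which should add to 15 through its γ-carbon, anti-selectively and with ligand control of the carbinol centre; aqueous work-up rejoins the route at 17.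

**Further compounds**
F1 | step 12 | (2S,3R)-3-[3,5-bis(benzyloxy)phenoxy]-3-[4-(benzyloxy)phenyl]-2-[Fl, 7-OTIPS]propanal | c1ccccc1COc1cc(OCc2ccccc2)cc(O[C@@H](c2ccc(OCc3ccccc3)cc2)[C@@H](C=O)c2c(O[Si](C(C)C)(C(C)C)C(C)C)cc(OCc3ccccc3)c3c(=O)cc(-c4ccc5OC(c6ccccc6)(c6ccccc6)Oc5c4)oc23)c1
F2 | step 12 | (2S,3R)-3-[3,5-bis(benzyloxy)phenoxy]-3-[4-(benzyloxy)phenyl]-2-[Fl, 7-OTIPS]propanoic acid | c1ccccc1COc1cc(OCc2ccccc2)cc(O[C@@H](c2ccc(OCc3ccccc3)cc2)[C@@H](C(=O)O)c2c(O[Si](C(C)C)(C(C)C)C(C)C)cc(OCc3ccccc3)c3c(=O)cc(-c4ccc5OC(c6ccccc6)(c6ccccc6)Oc5c4)oc23)c1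
F3 | step 12 | (2R,3S)-5,7-bis(benzyloxy)-2-[4-(benzyloxy)phenyl]-3-[Fl, 7-OTIPS]chroman-4-one | O=C1c2c(OCc3ccccc3)cc(OCc3ccccc3)cc2O[C@@H](c2ccc(OCc3ccccc3)cc2)[C@@H]1c1c(O[Si](C(C)C)(C(C)C)C(C)C)cc(OCc2ccccc2)c2c(=O)cc(-c3ccc4OC(c5ccccc5)(c5ccccc5)Oc4c3)oc12
F4 | step 8 | [3,5-bis(benzyloxy)phenyl](mesityl)iodonium tetrafluoroborate | Cc1cc(C)c([I+]c2cc(OCc3ccccc3)cc(OCc3ccccc3)c2)c(C)c1.F[B-](F)(F)F
F5 | step 7 | (E)-3-[Fl, 7-OTIPS]prop-2-en-1-ol | O=c1cc(-c2ccc3OC(c4ccccc4)(c4ccccc4)Oc3c2)oc2c(/C=C/CO)c(O[Si](C(C)C)(C(C)C)C(C)C)cc(OCc3ccccc3)c12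
F6 | step 7 | (E)-3-[Fl, 7-OTIPS]prop-2-en-1-yl chloride | O=c1cc(-c2ccc3OC(c4ccccc4)(c4ccccc4)Oc3c2)oc2c(/C=C/CCl)c(O[Si](C(C)C)(C(C)C)C(C)C)cc(OCc3ccccc3)c12
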